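**Retrosynthetic overview**
- The target comes from its C8 alcohol by methacrylation. The alcohol comes from a ring-closed C2 carbinol by oxidation and desilylation.
- The ten-membered carbocycle and the butenolide are disconnected together at C6–C7 and O6–C12. An acyclic C15 enal carrying a (Z)-β-triflyloxy enoate closes C6–C7 (the bond the germacrene cyclase makes) by Ni/Cr-mediated alkenylation. The C6 alkoxide then lactonizes onto C12 in the same flask, so the carbocycle forms first and the lactone second, with C6 set from C8.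
- The acyclic chain comes from two head-to-tail vinylogous Mukaiyama aldol additions of one C5 dienol ether (from prenal). The first makes C8–C9 and sets C8; the second makes C2–C3.
- The C7/C8/C11–C13 unit comes from the Morita–Baylis–Hillman adduct of methyl acrylate and dimethoxyacetaldehyde, by oxidation, acetate conjugate addition and chelation-controlled (Z)-enol triflation.

Assumption: germacrane numbering is used for the skeleton, the target SMILES is read as (6R,8S) with 1(10)E and 4E olefins, and the oxazaborolidinone from N-tosyl-D-tryptophan is taken to direct Si-face attack on the aldehydes (the L-promoter would be used if the sense proves opposite).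

**Route**

Step 1
Reactants: 1 3-methylbut-2-enal
Product: 2 (E)-tert-butyl(dimethyl)[(3-methylbuta-1,3-dien-1-yl)oxy]silane
Conditions: TBSOTf, Et3N, Et2O, 0 °C to rt
Reagents that add atoms: tert-butyldimethylsilyl trifluoromethanesulfonate, CC(C)(C)[Si](C)(C)OS(=O)(=O)C(F)(F)F
Why: Silyl dienol ether formation by O-silylation of the enal and γ-deprotonation by the amine, which gives the (E)-1-silyloxy diene used as the C5 unit in steps 6 and 8.

Step 2
Reactants: 3 methyl prop-2-enoate (methyl acrylate); 4 2,2-dimethoxyacetaldehyde (60% in water)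
Product: 5 methyl 3-hydroxy-4,4-dimethoxy-2-methylidenebutanoate (racemic)
Conditions: DABCO (0.5 equiv), 1,4-dioxane/H2O, rt
Reagents that add atoms: none
Why: Morita–Baylis–Hillman reaction of an activated α,α-dialkoxy aldehyde, which assembles C8, C7, C11, C12 and C13 in one step; the carbinol centre is removed in step 3.

Step 3
Reactants: 5 methyl 3-hydroxy-4,4-dimethoxy-2-methylidenebutanoate
Product: 7 methyl 2-[(acetyloxy)methyl]-4,4-dimethoxy-3-oxobutanoate (racemic), via enone 6 (not isolated)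
Conditions: Dess–Martin periodinane, CH2Cl2, 0 °C; then NaOAc, AcOH, rt
Reagents that add atoms: acetic acid, CC(=O)O
Why: Dess–Martin oxidation gives the 2-methylidene β-keto ester, and oxa-Michael addition of acetic acid to this doubly activated alkene (as in the formation of acetoxymethyl malonates) installs the C13 acetate; the new centre is enolizable and destroyed in step 4.

Step 4
Reactants: 7 methyl 2-[(acetyloxy)methyl]-4,4-dimethoxy-3-oxobutanoate
Product: 9 methyl (2Z)-2-[(acetyloxy)methyl]-4,4-dimethoxy-3-{[(trifluoromethyl)sulfonyl]oxy}but-2-enoate, via lithium enolate 8 (not isolated)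
Conditions: LiN(SiMe3)2, Et2O, −78 °C; then Tf2O, −78 °C
Reagents that add atoms: trifluoromethanesulfonic anhydride, O=S(=O)(OS(=O)(=O)C(F)(F)F)C(F)(F)F
Why: O-Triflation of the lithium-chelated (Z)-enolate of a β-keto ester gives the (Z)-enol triflate with TfO cis to CO2Me, the geometry needed for lactonization in step 9; working at −78 °C keeps the enolate from expelling acetate.

Step 5
Reactants: 9 methyl (2Z)-2-[(acetyloxy)methyl]-4,4-dimethoxy-3-{[(trifluoromethyl)sulfonyl]oxy}but-2-enoate
Product: 10 methyl (2Z)-2-[(acetyloxy)methyl]-4-oxo-3-{[(trifluoromethyl)sulfonyl]oxy}but-2-enoate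
Conditions: TFA/H2O (9:1), CH2Cl2, 0 °C to rt; used crude
Reagents that add atoms: water, O
Why: Acid hydrolysis of the dimethyl acetal frees the C8 aldehyde, while the enol triflate, allylic acetate and methyl ester are stable to aqueous acid.

Step 6
Reactants: 10 methyl (2Z)-2-[(acetyloxy)methyl]-4-oxo-3-{[(trifluoromethyl)sulfonyl]oxy}but-2-enoate; 2 (E)-tert-butyl(dimethyl)[(3-methylbuta-1,3-dien-1-yl)oxy]silane
Product: 11 methyl (2Z,4S,6E)-2-[(acetyloxy)methyl]-4-hydroxy-6-methyl-8-oxo-3-{[(trifluoromethyl)sulfonyl]oxy}octa-2,6-dienoate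
Conditions: B-phenyl oxazaborolidinone from N-tosyl-D-tryptophan and PhBCl2 (1.0 equiv), i-PrOH, EtCN, −78 °C
Reagents that add atoms: none
Why: Enantioselective vinylogous Mukaiyama aldol reaction in which the γ-carbon of the dienol ether adds to the Si face of the boron-bound aldehyde to set C8 as S, the s-trans diene gives the E-enal, and the far more electrophilic triflyloxy enal reacts in preference to the product enal.

Step 7
Reactants: 11 methyl (2Z,4S,6E)-2-[(acetyloxy)methyl]-4-hydroxy-6-methyl-8-oxo-3-{[(trifluoromethyl)sulfonyl]oxy}octa-2,6-dienoate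
Product: 12 methyl (2Z,4S,6E)-2-[(acetyloxy)methyl]-6-methyl-8-oxo-4-[(triethylsilyl)oxy]-3-{[(trifluoromethyl)sulfonyl]oxy}octa-2,6-dienoate
Conditions: TESOTf, 2,6-lutidine, CH2Cl2, −78 °C
Reagents that add atoms: triethylsilyl trifluoromethanesulfonate, CC[Si](CC)(CC)OS(=O)(=O)C(F)(F)F
Why: Silylation of the secondary alcohol is much faster than enolization of the enal under these conditions, and a silyl ether (unlike an ester) is a poor leaving group next to the alkenyl metal generated in step 9.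

Step 8
Reactants: 12 methyl (2Z,4S,6E)-2-[(acetyloxy)methyl]-6-methyl-8-oxo-4-[(triethylsilyl)oxy]-3-{[(trifluoromethyl)sulfonyl]oxy}octa-2,6-dienoate; 2 (E)-tert-butyl(dimethyl)[(3-methylbuta-1,3-dien-1-yl)oxy]silane
Product: 13 methyl (2Z,4S,6E,8S,10E)-2-[(acetyloxy)methyl]-8-hydroxy-6,10-dimethyl-12-oxo-4-[(triethylsilyl)oxy]-3-{[(trifluoromethyl)sulfonyl]oxy}dodeca-2,6,10-trienoate
Conditions: B-phenyl oxazaborolidinone from N-tosyl-D-tryptophan and PhBCl2 (1.0 equiv), i-PrOH, EtCN, −78 °C; 1.1 equiv of 2, stopped before full conversion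
Reagents that add atoms: none
Why: A second vinylogous Mukaiyama aldol reaction (1,2-addition to the enal) completes the C15 chain with the 4E-enal; the same promoter gives one carbinol epimer (Si-face attack, S) so the cyclization is run on a single diastereomer, although this centre is oxidized in step 10.

Step 9
Reactants: 13 methyl (2Z,4S,6E,8S,10E)-2-[(acetyloxy)methyl]-8-hydroxy-6,10-dimethyl-12-oxo-4-[(triethylsilyl)oxy]-3-{[(trifluoromethyl)sulfonyl]oxy}dodeca-2,6,10-trienoate
Product: 15 (2S,6R,8S)-13-acetoxy-2-hydroxy-8-(triethylsilyloxy)germacra-1(10)E,4E,7(11)-trien-12,6-olide, via hydroxy ester 14 (not isolated)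
Conditions: CrCl2 (10 equiv), NiCl2 (0.1 equiv), degassed DMF, rt, 0.002 M, syringe-pump addition over 12 h; aq. NH4Cl work-up, then PPTS (cat.), CH2Cl2
Reagents that add atoms: none
Why: Proposed new method: zerovalent nickel (made from NiCl2 by CrCl2) inserts into the C7–OTf bond and transmetallation gives a (Z)-β-chromio enoate of trivalent chromium that adds across the chain to the C6 enal (Nozaki–Hiyama–Kishi reaction; closest precedents are Ni/Cr macrocyclizations of alkenyl iodides and triflates and butenolide formation from (Z)-β-iodoacrylates and aldehydes), the resulting alkoxide then attacks the cis methyl ester to close the lactone, and C6 is set from C8 because A(1,3) strain against CH2OAc holds H-8 in the olefin plane, so that the C9 and C5 arms flank the planar C6–C7–C8 unit from opposite faces (no syn-pentane contact) and O-6 is delivered beside the ester to give 6R with 8S.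

Step 10
Reactants: 15 (2S,6R,8S)-13-acetoxy-2-hydroxy-8-(triethylsilyloxy)germacra-1(10)E,4E,7(11)-trien-12,6-olide
Product: 16 (6R,8S)-13-acetoxy-2-oxo-8-(triethylsilyloxy)germacra-1(10)E,4E,7(11)-trien-12,6-olide
Conditions: Dess–Martin periodinane, NaHCO3, CH2Cl2, 0 °C
Reagents that add atoms: none
Why: Dess–Martin oxidation of the only free (allylic) alcohol gives the 1(10)-en-2-one; doing this after ring closure avoids an acyclic enal–ketone in which C3 would sit between two carbonyl-activated π systems and enolize.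

Step 11
Reactants: 16 (6R,8S)-13-acetoxy-2-oxo-8-(triethylsilyloxy)germacra-1(10)E,4E,7(11)-trien-12,6-olide
Product: 17 (6R,8S)-13-acetoxy-8-hydroxy-2-oxogermacra-1(10)E,4E,7(11)-trien-12,6-olide
Conditions: HF·pyridine, pyridine, THF, 0 °C
Reagents that add atoms: none
Why: Fluoride-mediated cleavage of the triethylsilyl ether under buffered, non-basic conditions spares the base-sensitive 13-acetoxy butenolide and leaves C8 untouched.

Step 12
Reactants: 17 (6R,8S)-13-acetoxy-8-hydroxy-2-oxogermacra-1(10)E,4E,7(11)-trien-12,6-olide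
Product: 18 (6R,8S)-13-acetoxy-8-(methacryloyloxy)-2-oxogermacra-1(10)E,4E,7(11)-trien-12,6-olide (CNP0325594.1)
Conditions: methacrylic anhydride, Et3N, DMAP (cat.), CH2Cl2, 0 °C
Reagents that add atoms: methacrylic anhydride, C=C(C)C(=O)OC(=O)C(C)=C
Why: DMAP-catalysed acylation of the secondary alcohol proceeds with retention at C8 and installs the methacrylate last, so it never sits next to an alkenyl metal.

**Compound list**

1 | 3-methylbut-2-enal | CC(C)=CC=O | starting material
2 | (E)-tert-butyl(dimethyl)[(3-methylbuta-1,3-dien-1-yl)oxy]silane | C=C(C)/C=C/O[Si](C)(C)C(C)(C)C | intermediate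
3 | methyl prop-2-enoate (methyl acrylate) | C=CC(=O)OC | starting material
4 | 2,2-dimethoxyacetaldehyde | COC(OC)C=O | starting material
5 | methyl 3-hydroxy-4,4-dimethoxy-2-methylidenebutanoate (racemic) | COC(OC)C(O)C(=C)C(=O)OC | intermediate
6 | methyl 4,4-dimethoxy-2-methylidene-3-oxobutanoate (not isolated) | COC(OC)C(=O)C(=C)C(=O)OC | intermediate
7 | methyl 2-[(acetyloxy)methyl]-4,4-dimethoxy-3-oxobutanoate (racemic) | COC(OC)C(=O)C(COC(C)=O)C(=O)OC | intermediate
8 | lithium (2Z)-3-[(acetyloxy)methyl]-1,1,4-trimethoxy-4-oxobut-2-en-2-olate (not isolated) | [Li+].COC(OC)/C([O-])=C(\COC(C)=O)C(=O)OC | intermediate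
9 | methyl (2Z)-2-[(acetyloxy)methyl]-4,4-dimethoxy-3-{[(trifluoromethyl)sulfonyl]oxy}but-2-enoate | COC(OC)/C(OS(=O)(=O)C(F)(F)F)=C(\COC(C)=O)C(=O)OC | intermediate
10 | methyl (2Z)-2-[(acetyloxy)methyl]-4-oxo-3-{[(trifluoromethyl)sulfonyl]oxy}but-2-enoate | O=C/C(OS(=O)(=O)C(F)(F)F)=C(\COC(C)=O)C(=O)OC | intermediate
11 | methyl (2Z,4S,6E)-2-[(acetyloxy)methyl]-4-hydroxy-6-methyl-8-oxo-3-{[(trifluoromethyl)sulfonyl]oxy}octa-2,6-dienoate | O=C/C=C(\C)C[C@H](O)/C(OS(=O)(=O)C(F)(F)F)=C(\COC(C)=O)C(=O)OC | intermediate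
12 | methyl (2Z,4S,6E)-2-[(acetyloxy)methyl]-6-methyl-8-oxo-4-[(triethylsilyl)oxy]-3-{[(trifluoromethyl)sulfonyl]oxy}octa-2,6-dienoate | O=C/C=C(\C)C[C@H](O[Si](CC)(CC)CC)/C(OS(=O)(=O)C(F)(F)F)=C(\COC(C)=O)C(=O)OC | intermediate
13 | methyl (2Z,4S,6E,8S,10E)-2-[(acetyloxy)methyl]-8-hydroxy-6,10-dimethyl-12-oxo-4-[(triethylsilyl)oxy]-3-{[(trifluoromethyl)sulfonyl]oxy}dodeca-2,6,10-trienoate | O=C/C=C(\C)C[C@H](O)/C=C(\C)C[C@H](O[Si](CC)(CC)CC)/C(OS(=O)(=O)C(F)(F)F)=C(\COC(C)=O)C(=O)OC | intermediate
14 | methyl (2S,6R,8S)-13-acetoxy-2,6-dihydroxy-8-(triethylsilyloxy)germacra-1(10)E,4E,7(11)-trien-12-oate, C12 cis to C6, held in the flask as its 6-alkoxide of trivalent chromium (not isolated) | CC[Si](CC)(CC)O[C@H]1C/C(C)=C/[C@@H](O)C/C(C)=C/[C@@H](O)/C1=C(/COC(C)=O)C(=O)OC | intermediate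
15 | (2S,6R,8S)-13-acetoxy-2-hydroxy-8-(triethylsilyloxy)germacra-1(10)E,4E,7(11)-trien-12,6-olide | CC[Si](CC)(CC)O[C@H]1C/C(C)=C/[C@@H](O)C/C(C)=C/[C@H]2OC(=O)C(COC(C)=O)=C12 | intermediate
16 | (6R,8S)-13-acetoxy-2-oxo-8-(triethylsilyloxy)germacra-1(10)E,4E,7(11)-trien-12,6-olide | CC[Si](CC)(CC)O[C@H]1C/C(C)=C/C(=O)C/C(C)=C/[C@H]2OC(=O)C(COC(C)=O)=C12 | intermediate
17 | (6R,8S)-13-acetoxy-8-hydroxy-2-oxogermacra-1(10)E,4E,7(11)-trien-12,6-olide | O[C@H]1C/C(C)=C/C(=O)C/C(C)=C/[C@H]2OC(=O)C(COC(C)=O)=C12 | intermediate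
18 | (6R,8S)-13-acetoxy-8-(methacryloyloxy)-2-oxogermacra-1(10)E,4E,7(11)-trien-12,6-olide | C=C(C)C(=O)O[C@H]1C/C(C)=C/C(=O)C/C(C)=C/[C@H]2OC(=O)C(COC(C)=O)=C12 | target

**Step count and risks**

Total: 12 steps. Longest linear sequence: 11 steps (steps 2 to 12); step 1 prepares the C5 dienol ether that is used twice.

The three steps most likely to fail:

1. Step 9 (ring closure and lactonization). A ten-membered closure with a tetrasubstituted alkenyl metal is slow, and the C6 configuration rests on substrate control that may go the other way. Fallback, setting out from 10 and coming back at 18: if the closure works but gives the epimer with O-6 and O-8 on opposite faces, the substrate-controlled sense is kept and C8 is corrected at the end. Aldehyde 10 is taken through steps 6 to 8 with the N-tosyl-L-tryptophan promoter to give the (4R) alcohol F1, its triethylsilyl ether F2 and the (4R,8R) aldol product F3. The Ni/Cr closure of F3 then runs in the mirror-image mode through the hydroxy ester F4 (not isolated) to the (2R,6R,8R) lactone alcohol F5. Dess–Martin oxidation gives the (6R,8R) enone F6 and HF·pyridine the (6R,8R) alcohol F7. Mitsunobu esterification of F7 with methacrylic acid (PPh3, DIAD, toluene, 0 °C) inverts C8 and gives 18.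

2. Step 8 (second vinylogous aldol). The product enal is as electrophilic as the substrate enal, so over-addition and oligomers are likely. Fallback, setting out from 12 and coming back at 13: the C5 unit is built in two parts. Allylboration of 12 with 2-methylallylboronic acid pinacol ester, catalysed by (S)-3,3'-bis(2,4,6-triisopropylphenyl)-1,1'-binaphthyl-2,2'-diyl hydrogen phosphate (toluene, −30 °C), gives the homoallylic alcohol F8. Cross-metathesis of F8 with crotonaldehyde (second-generation Hoveyda–Grubbs catalyst, RuCl2(H2IMes)(=CH-C6H4-2-OiPr), CH2Cl2, 40 °C) gives 13 after removal of the minor 10Z isomer.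

3. Step 6 (first vinylogous aldol). The densely functionalized triflyloxy enal is untested with this promoter; an uncatalysed background reaction could erode the enantiomeric excess, or the sense could be opposite to that assumed. Fallback, setting out from 10 and coming back at 11: the addition of 2 is run with BF3·OEt2 and i-PrOH (CH2Cl2, −78 °C) to give the racemic alcohol F9. Kinetic resolution with Amano lipase PS and vinyl acetate (t-BuOMe, 30 °C) acetylates the (4R) enantiomer to the acetate F10 and leaves 11.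

**Further compounds**

F1 | step 9 | methyl (2Z,4R,6E)-2-[(acetyloxy)methyl]-4-hydroxy-6-methyl-8-oxo-3-{[(trifluoromethyl)sulfonyl]oxy}octa-2,6-dienoate | O=C/C=C(\C)C[C@@H](O)/C(OS(=O)(=O)C(F)(F)F)=C(\COC(C)=O)C(=O)OC
F2 | step 9 | methyl (2Z,4R,6E)-2-[(acetyloxy)methyl]-6-methyl-8-oxo-4-[(triethylsilyl)oxy]-3-{[(trifluoromethyl)sulfonyl]oxy}octa-2,6-dienoate | O=C/C=C(\C)C[C@@H](O[Si](CC)(CC)CC)/C(OS(=O)(=O)C(F)(F)F)=C(\COC(C)=O)C(=O)OC
F3 | step 9 | methyl (2Z,4R,6E,8R,10E)-2-[(acetyloxy)methyl]-8-hydroxy-6,10-dimethyl-12-oxo-4-[(triethylsilyl)oxy]-3-{[(trifluoromethyl)sulfonyl]oxy}dodeca-2,6,10-trienoate | O=C/C=C(\C)C[C@@H](O)/C=C(\C)C[C@@H](O[Si](CC)(CC)CC)/C(OS(=O)(=O)C(F)(F)F)=C(\COC(C)=O)C(=O)OC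
F4 | step 9 | methyl (2R,6R,8R)-13-acetoxy-2,6-dihydroxy-8-(triethylsilyloxy)germacra-1(10)E,4E,7(11)-trien-12-oate, C12 cis to C6 (not isolated) | CC[Si](CC)(CC)O[C@@H]1C/C(C)=C/[C@H](O)C/C(C)=C/[C@@H](O)/C1=C(/COC(C)=O)C(=O)OC
F5 | step 9 | (2R,6R,8R)-13-acetoxy-2-hydroxy-8-(triethylsilyloxy)germacra-1(10)E,4E,7(11)-trien-12,6-olide | CC[Si](CC)(CC)O[C@@H]1C/C(C)=C/[C@H](O)C/C(C)=C/[C@H]2OC(=O)C(COC(C)=O)=C12
F6 | step 9 | (6R,8R)-13-acetoxy-2-oxo-8-(triethylsilyloxy)germacra-1(10)E,4E,7(11)-trien-12,6-olide | CC[Si](CC)(CC)O[C@@H]1C/C(C)=C/C(=O)C/C(C)=C/[C@H]2OC(=O)C(COC(C)=O)=C12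
F7 | step 9 | (6R,8R)-13-acetoxy-8-hydroxy-2-oxogermacra-1(10)E,4E,7(11)-trien-12,6-olide | O[C@@H]1C/C(C)=C/C(=O)C/C(C)=C/[C@H]2OC(=O)C(COC(C)=O)=C12
F8 | step 8 | methyl (2Z,4S,6E,8S)-2-[(acetyloxy)methyl]-8-hydroxy-6,10-dimethyl-4-[(triethylsilyl)oxy]-3-{[(trifluoromethyl)sulfonyl]oxy}undeca-2,6,10-trienoate | C=C(C)C[C@H](O)/C=C(\C)C[C@H](O[Si](CC)(CC)CC)/C(OS(=O)(=O)C(F)(F)F)=C(\COC(C)=O)C(=O)OC
F9 | step 6 | methyl (2Z,6E)-2-[(acetyloxy)methyl]-4-hydroxy-6-methyl-8-oxo-3-{[(trifluoromethyl)sulfonyl]oxy}octa-2,6-dienoate (racemic) | O=C/C=C(\C)CC(O)/C(OS(=O)(=O)C(F)(F)F)=C(\COC(C)=O)C(=O)OC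
F10 | step 6 | methyl (2Z,4R,6E)-4-(acetyloxy)-2-[(acetyloxy)methyl]-6-methyl-8-oxo-3-{[(trifluoromethyl)sulfonyl]oxy}octa-2,6-dienoate | O=C/C=C(\C)C[C@@H](OC(C)=O)/C(OS(=O)(=O)C(F)(F)F)=C(\COC(C)=O)C(=O)OC
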